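**Retrosynthetic overview**
- The route rests on ring A: C5, C6, C7 and C8 carry four adjacent oxygens (5-OH para to 8-OMe), and the C4a=C8a bond is also a C=C of the γ-pyrone ring C. A squarate C4 unit fused onto a 4-pyranone C=C supplies exactly this.
- Final operations: methylation of O8 (O5 is held by its hydrogen bond to the C4 carbonyl) and hydrogenolysis of the 2'-O-benzyl ether.
- Key disconnection: C8–C8a of ring A, leading back to a 4-hydroxy-4-(4-pyranon-3-yl)cyclobutenone, made from dimethyl squarate and the C5-magnesiated 2-aryl-3-methoxy-4-pyranone.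
- Ring C: the 2-aryl-3-hydroxy-4-pyranone comes from an aryl furyl carbinol (Achmatowicz oxidation, acetal, epoxidation, acid), itself from furan and benzylated 2-hydroxy-4-methoxybenzaldehyde.
- Ring order: B (bought), then C, then A.

Key step: step 9

Remark: the target is achiral. Compounds 5, 13 and 15 are racemates and 6–8 are diastereomer mixtures, used as such, because every stereocentre is erased in step 6 or step 9.

**Step 1**
Reactants: 1 2-hydroxy-4-methoxybenzaldehyde
Product: 2 2-(benzyloxy)-4-methoxybenzaldehyde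
Conditions: BnBr, K2CO3, DMF, 60 °C
Reagents that add atoms: benzyl bromide, BrCc1ccccc1
Why: Williamson etherification of the phenol; the benzyl group masks O2' through the organometallic and methylation steps and is removable at the end by hydrogenolysis.

**Step 2**
Reactants: 3 furan; 2 2-(benzyloxy)-4-methoxybenzaldehyde
Product: 5 (2-benzyloxy-4-methoxyphenyl)(furan-2-yl)methanol (racemic), via 2-furyllithium 4 (not isolated)
Conditions: furan, n-BuLi, THF, 0 °C; then 2, −78 °C; H2O quench
Reagents that add atoms: none
Why: α-Lithiation of furan followed by 1,2-addition to the aldehyde; the carbinol centre forms as a racemate and is erased in step 6.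

**Step 3**
Reactants: 5 (2-benzyloxy-4-methoxyphenyl)(furan-2-yl)methanol
Product: 6 2-(2-benzyloxy-4-methoxyphenyl)-6-hydroxy-2H-pyran-3(6H)-one (mixture of anomers)
Conditions: t-BuOOH, VO(acac)2 (cat.), CH2Cl2, 0 °C to rt
Reagents that add atoms: tert-butyl hydroperoxide, CC(C)(C)OO
Why: Achmatowicz rearrangement under neutral, hydroxyl-directed vanadium catalysis, chosen so that neither the acid-labile carbinol nor the electron-rich arene is attacked; the C6 configuration is of no consequence.

**Step 4**
Reactants: 6 2-(2-benzyloxy-4-methoxyphenyl)-6-hydroxy-2H-pyran-3(6H)-one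
Product: 7 2-(2-benzyloxy-4-methoxyphenyl)-6-methoxy-2H-pyran-3(6H)-one (mixture of diastereomers)
Conditions: HC(OMe)3, BF3·OEt2 (cat.), CH2Cl2, −20 to 0 °C
Reagents that add atoms: trimethyl orthoformate, COC(OC)OC
Why: Acid-catalysed acetalisation through the ring oxocarbenium ion; capping the hemiacetal keeps the ring from opening under the basic epoxidation that follows.

**Step 5**
Reactants: 7 2-(2-benzyloxy-4-methoxyphenyl)-6-methoxy-2H-pyran-3(6H)-one
Product: 8 4-(2-benzyloxy-4-methoxyphenyl)-2-methoxy-3,7-dioxabicyclo[4.1.0]heptan-5-one (mixture of diastereomers)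
Conditions: 30% aq. H2O2, NaOH (cat.), MeOH, 0 °C
Reagents that add atoms: hydrogen peroxide, OO
Why: Weitz–Scheffer nucleophilic epoxidation of the enone, expected anti to the acetal methoxyl; the epoxide configuration does not matter because both carbons become sp2 in step 6.

**Step 6**
Reactants: 8 4-(2-benzyloxy-4-methoxyphenyl)-2-methoxy-3,7-dioxabicyclo[4.1.0]heptan-5-one
Product: 9 2-(2-benzyloxy-4-methoxyphenyl)-3-hydroxy-4H-pyran-4-one
Conditions: 1 M aq. H2SO4, 1,4-dioxane, 90 °C
Reagents that add atoms: none
Why: Acid isomerises the α,β-epoxy ketone to the 3,4-dione with the oxygen kept on C4, methanol is lost from C6 by β-elimination and enolisation toward C2 gives the aromatic γ-pyrone, as in the maltol synthesis from furyl carbinols; all stereocentres of 8 are erased and the benzyl aryl ether should survive dilute aqueous acid.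

**Step 7**
Reactants: 9 2-(2-benzyloxy-4-methoxyphenyl)-3-hydroxy-4H-pyran-4-one
Product: 10 2-(2-benzyloxy-4-methoxyphenyl)-3-methoxy-4H-pyran-4-one
Conditions: MeI, K2CO3, acetone, reflux
Reagents that add atoms: iodomethane, CI
Why: Williamson O-methylation of the acidic enolic hydroxyl, which installs the future 3-OMe of the flavone.

**Step 8**
Reactants: 10 2-(2-benzyloxy-4-methoxyphenyl)-3-methoxy-4H-pyran-4-one; 11 dimethyl squarate
Product: 13 4-[6-(2-benzyloxy-4-methoxyphenyl)-5-methoxy-4-oxo-4H-pyran-3-yl]-4-hydroxy-2,3-dimethoxycyclobut-2-en-1-one (racemic), via pyranon-3-ylmagnesium chloride 12 (not isolated)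
Conditions: TMPMgCl·LiCl (TMP = 2,2,6,6-tetramethylpiperidide), THF, −40 °C; then cannulation into 11, THF, −78 to −40 °C; sat. aq. NH4Cl
Reagents that add atoms: none
Why: Carbonyl-directed magnesiation by the hindered, Lewis-acid-free magnesium amide should take the C5–H next to C4=O (the selectivity such bases show at C5 of uracils and C3 of chromones) rather than the C6–H next to the ring oxygen, and the Grignard then adds 1,2 to one of the two equivalent squarate ketones, the standard entry to 4-substituted 4-hydroxycyclobutenones; the carbinol centre is racemic and is erased in step 9.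

**Step 9**
Reactants: 13 4-[6-(2-benzyloxy-4-methoxyphenyl)-5-methoxy-4-oxo-4H-pyran-3-yl]-4-hydroxy-2,3-dimethoxycyclobut-2-en-1-one
Product: 16 2-(2-benzyloxy-4-methoxyphenyl)-5,8-dihydroxy-3,6,7-trimethoxy-4H-chromen-4-one, via dienylketene 14 (not isolated), via 8aH-chromene-4,8-dione 15 (not isolated)
Conditions: degassed PhMe, 110 °C, Ar
Reagents that add atoms: none
Why: Heating cleaves the C1–C4 bond of the cyclobutenone by conrotatory 4π electrocyclic opening to the dienylketene 14, with the donor hydroxyl rotating outward so that the pyranonyl group lies cis to the ketene. The ketene carbon then bonds to the hydrogen-bearing pyranone carbon (the future C8a) in a thermal 6π electrocyclisation across the ketene C=C, the enol C=C and the pyranone C=C, which forms C8–C8a and closes ring A as the six-membered dienone 15. Transfer of the 8a-hydrogen to the C8 carbonyl oxygen (enolisation) aromatises ring A to the 5,8-hydroquinone 16, with the squarate carbons becoming C5–C8 and all four oxygens already in place. The closest known reaction is the thermal ring expansion of 4-aryl-, 4-heteroaryl- and 4-alkenyl-4-hydroxycyclobutenones derived from squarate esters to hydroquinones (Moore rearrangement), the pyranone C=C here playing the alkenyl arm. No stereocentre is formed, since the carbinol carbon of 13 and C8a of 15 both end up sp2. The step needs outward rotation of the hydroxyl (otherwise the ketene is trapped by the hydroxyl as a butenolide), which the free 4-OH donor secures, and closure at carbon rather than at the pyranone carbonyl oxygen, which is secured because only the C–H carbon completes a six-membered ring; air is excluded so that 16 is not oxidised to the quinone.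

**Step 10**
Reactants: 16 2-(2-benzyloxy-4-methoxyphenyl)-5,8-dihydroxy-3,6,7-trimethoxy-4H-chromen-4-one
Product: 17 2-(2-benzyloxy-4-methoxyphenyl)-5-hydroxy-3,6,7,8-tetramethoxy-4H-chromen-4-one
Conditions: MeI (1.1 equiv), K2CO3, degassed acetone, Ar, rt
Reagents that add atoms: iodomethane, CI
Why: Williamson methylation should take the free 8-OH, because the 5-OH is locked in a hydrogen bond to the C4 carbonyl (the classical inertness of flavone 5-hydroxyls) and O2' is still benzylated.

**Step 11**
Reactants: 17 2-(2-benzyloxy-4-methoxyphenyl)-5-hydroxy-3,6,7,8-tetramethoxy-4H-chromen-4-one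
Product: 18 5,2'-dihydroxy-3,6,7,8,4'-pentamethoxyflavone
Conditions: H2 (1 atm), Pd/C (10%), EtOAc/MeOH, rt
Reagents that add atoms: none
Why: Hydrogenolysis of the benzyl aryl ether; the tetrasubstituted C2=C3 bond, the carbonyl and the methyl ethers should be untouched under these mild conditions.

**Compound list**
1 | 2-hydroxy-4-methoxybenzaldehyde | COc1ccc(C=O)c(O)c1 | starting material
2 | 2-(benzyloxy)-4-methoxybenzaldehyde | COc1ccc(C=O)c(OCc2ccccc2)c1 | intermediate
3 | furan | c1ccoc1 | starting material
4 | 2-furyllithium | [Li]c1ccco1 | intermediate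
5 | (2-benzyloxy-4-methoxyphenyl)(furan-2-yl)methanol (racemic) | COc1ccc(C(O)c2ccco2)c(OCc2ccccc2)c1 | intermediate
6 | 2-(2-benzyloxy-4-methoxyphenyl)-6-hydroxy-2H-pyran-3(6H)-one (mixture of anomers, racemic) | COc1ccc(C2OC(O)C=CC2=O)c(OCc2ccccc2)c1 | intermediate
7 | 2-(2-benzyloxy-4-methoxyphenyl)-6-methoxy-2H-pyran-3(6H)-one (mixture of diastereomers, racemic) | COc1ccc(C2OC(OC)C=CC2=O)c(OCc2ccccc2)c1 | intermediate
8 | 4-(2-benzyloxy-4-methoxyphenyl)-2-methoxy-3,7-dioxabicyclo[4.1.0]heptan-5-one (mixture of diastereomers, racemic) | COc1ccc(C2OC(OC)C3OC3C2=O)c(OCc2ccccc2)c1 | intermediate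
9 | 2-(2-benzyloxy-4-methoxyphenyl)-3-hydroxy-4H-pyran-4-one | COc1ccc(-c2occc(=O)c2O)c(OCc2ccccc2)c1 | intermediate
10 | 2-(2-benzyloxy-4-methoxyphenyl)-3-methoxy-4H-pyran-4-one | COc1ccc(-c2occc(=O)c2OC)c(OCc2ccccc2)c1 | intermediate
11 | dimethyl squarate (3,4-dimethoxycyclobut-3-ene-1,2-dione) | COC1=C(OC)C(=O)C1=O | starting material
12 | chloro[6-(2-benzyloxy-4-methoxyphenyl)-5-methoxy-4-oxo-4H-pyran-3-yl]magnesium (LiCl complex) | COC1=C(c2ccc(OC)cc2OCc2ccccc2)OC=C([Mg]Cl)C1=O | intermediate
13 | 4-[6-(2-benzyloxy-4-methoxyphenyl)-5-methoxy-4-oxo-4H-pyran-3-yl]-4-hydroxy-2,3-dimethoxycyclobut-2-en-1-one (racemic) | COC1=C(OC)C(O)(C2=COC(c3ccc(OC)cc3OCc3ccccc3)=C(OC)C2=O)C1=O | intermediate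
14 | (Z)-4-[6-(2-benzyloxy-4-methoxyphenyl)-5-methoxy-4-oxo-4H-pyran-3-yl]-4-hydroxy-2,3-dimethoxybuta-1,3-dien-1-one (dienylketene) | O=C=C(OC)/C(OC)=C(O)\C1=COC(c2ccc(OC)cc2OCc2ccccc2)=C(OC)C1=O | intermediate
15 | 2-(2-benzyloxy-4-methoxyphenyl)-5-hydroxy-3,6,7-trimethoxy-8aH-chromene-4,8-dione (racemic) | COC1=C(OC)C(=O)C2OC(c3ccc(OC)cc3OCc3ccccc3)=C(OC)C(=O)C2=C1O | intermediate
16 | 2-(2-benzyloxy-4-methoxyphenyl)-5,8-dihydroxy-3,6,7-trimethoxy-4H-chromen-4-one | COc1ccc(-c2oc3c(O)c(OC)c(OC)c(O)c3c(=O)c2OC)c(OCc2ccccc2)c1 | intermediate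
17 | 2-(2-benzyloxy-4-methoxyphenyl)-5-hydroxy-3,6,7,8-tetramethoxy-4H-chromen-4-one | COc1ccc(-c2oc3c(OC)c(OC)c(OC)c(O)c3c(=O)c2OC)c(OCc2ccccc2)c1 | intermediate
18 | 5,2'-dihydroxy-3,6,7,8,4'-pentamethoxyflavone | COc1ccc(-c2oc3c(OC)c(OC)c(OC)c(O)c3c(=O)c2OC)c(O)c1 | target

Total step count: 11. Longest linear sequence: 11 steps (1 to 18); furan 3 and dimethyl squarate 11 enter as bought reagents.

**Steps most likely to fail**

1. Step 9. The ketene may fail to close onto the oxygen-bearing pyranone carbon, which is the electron-poor end of the enone, and be diverted to a butenolide by attack of the hydroxyl or to oligomers. The fallback sets out from 10 and comes back at 16; it reverses the polarity pairing by fusing through the other pyranone carbon. Lithium 2,2,6,6-tetramethylpiperidide in THF at −78 °C should deprotonate 10 next to the ring oxygen (as in C2-lithiation of chromones) to give the 6-lithiopyranone F1. Addition of F1 to 11 should give the regioisomeric adduct 4-[6-(2-benzyloxy-4-methoxyphenyl)-5-methoxy-4-oxo-4H-pyran-2-yl]-4-hydroxy-2,3-dimethoxycyclobut-2-en-1-one F2. On heating in toluene, F2 should open to the (Z)-dienylketene F3, whose ketene carbon now meets the nucleophilic C–H carbon α to the pyranone carbonyl. Closure should give the 4aH-chromene-4,5-dione F4, whose 4a-hydrogen lies between two carbonyls and enolises readily. Because the 5,8-dihydroxy-6,7-dimethoxy pattern is symmetric, the product is the same hydroquinone 16, although the new bond is then C5–C4a.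

2. Step 8. Metalation may occur at C6 instead of C5, or the magnesiated pyranone may fragment by β-elimination of the ring oxygen before it adds. The fallback sets out from 10 and comes back at 12, with the position fixed by mechanism instead of by the base. Pyrrolidine in ethanol should add to C6 and open the ring to the enaminone 1-(2-benzyloxy-4-methoxyphenyl)-2-methoxy-5-(pyrrolidin-1-yl)pent-4-ene-1,3-dione F5. Iodine should then iodinate the enaminone α-carbon and trigger recyclisation with loss of pyrrolidine, as in the synthesis of 3-iodochromones from enaminones, to give 2-(2-benzyloxy-4-methoxyphenyl)-5-iodo-3-methoxy-4H-pyran-4-one F6; iodine alone does not touch the dialkoxyarene. Iodine–magnesium exchange on F6 with iPrMgCl·LiCl in THF at −40 °C should deliver 12, which is added to 11 as in step 8.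

3. Step 10. Discrimination between the two phenols may be lost (over-methylation), or the hydroquinone may be oxidised to the quinone under base. The fallback sets out from 16 and comes back at 18. Exhaustive methylation with excess MeI and K2CO3 in DMF under argon should give the pentamethyl ether 2-(2-benzyloxy-4-methoxyphenyl)-3,5,6,7,8-pentamethoxy-4H-chromen-4-one F7. BCl3 in CH2Cl2 at −78 to 0 °C should then cleave only the 5-OMe, through the six-membered boron chelate with the C4 carbonyl, together with the benzyl ether, giving 18 directly.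

**Further compounds**
F1 | step 9 | [6-(2-benzyloxy-4-methoxyphenyl)-5-methoxy-4-oxo-4H-pyran-2-yl]lithium | COC1=C(c2ccc(OC)cc2OCc2ccccc2)OC([Li])=CC1=O
F2 | step 9 | 4-[6-(2-benzyloxy-4-methoxyphenyl)-5-methoxy-4-oxo-4H-pyran-2-yl]-4-hydroxy-2,3-dimethoxycyclobut-2-en-1-one (racemic) | COC1=C(OC)C(O)(C2=CC(=O)C(OC)=C(c3ccc(OC)cc3OCc3ccccc3)O2)C1=O
F3 | step 9 | (Z)-4-[6-(2-benzyloxy-4-methoxyphenyl)-5-methoxy-4-oxo-4H-pyran-2-yl]-4-hydroxy-2,3-dimethoxybuta-1,3-dien-1-one | O=C=C(OC)/C(OC)=C(O)\C1=CC(=O)C(OC)=C(c2ccc(OC)cc2OCc2ccccc2)O1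
F4 | step 9 | 2-(2-benzyloxy-4-methoxyphenyl)-8-hydroxy-3,6,7-trimethoxy-4aH-chromene-4,5-dione (racemic) | COC1=C(OC)C(=O)C2C(=O)C(OC)=C(c3ccc(OC)cc3OCc3ccccc3)OC2=C1O
F5 | step 8 | (E)-1-(2-benzyloxy-4-methoxyphenyl)-2-methoxy-5-(pyrrolidin-1-yl)pent-4-ene-1,3-dione (racemic, enolisable) | COc1ccc(C(=O)C(OC)C(=O)/C=C/N2CCCC2)c(OCc2ccccc2)c1
F6 | step 8 | 2-(2-benzyloxy-4-methoxyphenyl)-5-iodo-3-methoxy-4H-pyran-4-one | COc1ccc(-c2occ(I)c(=O)c2OC)c(OCc2ccccc2)c1
F7 | step 10 | 2-(2-benzyloxy-4-methoxyphenyl)-3,5,6,7,8-pentamethoxy-4H-chromen-4-one | COc1ccc(-c2oc3c(OC)c(OC)c(OC)c(OC)c3c(=O)c2OC)c(OCc2ccccc2)c1
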